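The retrosynthesis first removes the ring oxygen of ring D (the five-membered hydroxy lactone on ring B). Cutting its two C–O bonds and joining the lactol carbon to the lactone carbonyl contracts ring D to a cyclobutenone fused to ring B. This works because the lactol carbon, the only stereocentre, lies between ring B and that ring oxygen, so it maps onto the oxygen-bearing sp3 carbon next to the ketone of an α-silyloxy benzocyclobutenone.
Further cuts: the ester C–O bond of the seven-membered ring C, the diaryl ether C–O bond on ring A, and the two C–C bonds that tie the two-carbon unit to ring B.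
Forward order: the four-membered ring is built on ring B by aryne [2+2] cycloaddition, ring A is attached through the ether oxygen by SNAr, ring C is closed by carbodiimide lactonisation, and ring D arises last by oxygen insertion; acidic fluoride then removes both silyl groups.
Stereochemistry: the carbinol centre comes from a CBS reduction of a benzocyclobutenedione monoketal. It cannot enolise (the enol would be an antiaromatic benzocyclobutadiene) and is carried with retention into the lactol by the 1,2-shift.

Key step: step 18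

Remark: a 3-hydroxyphthalide lactol can in principle epimerise through its ring-opened formyl acid; it is assumed to hold its configuration under cold, acidic, base-free handling, which the last step observes.

Step 1
Reactants: 1 5-bromo-1,3-dimethoxy-2-methylbenzene
Product: 2 5-bromo-2-methylbenzene-1,3-diol
Conditions: BBr3, CH2Cl2, −78 °C to rt; H2O
Reagents that add atoms: none
Why: Lewis-acid cleavage of aryl methyl ethers with BBr3 frees both phenols, so that groups removable by hydrogenolysis can replace methyl groups that could not later be told apart from the ring A methoxy group.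

Step 2
Reactants: 2 5-bromo-2-methylbenzene-1,3-diol
Product: 3 1,3-bis(benzyloxy)-5-bromo-2-methylbenzene
Conditions: BnBr, K2CO3, DMF, rt
Reagents that add atoms: benzyl bromide, BrCc1ccccc1
Why: Williamson ether synthesis; benzyl ethers should tolerate the amide base, hydride, organolithium and carbonate steps that follow and fall together with the benzyl ester in step 15.

Step 3
Reactants: 3 1,3-bis(benzyloxy)-5-bromo-2-methylbenzene; 4 tris(trimethylsilyloxy)ethene
Product: 8 racemic 2,4-bis(benzyloxy)-8,8-dimethoxy-3-methylbicyclo[4.2.0]octa-1,3,5-trien-7-ol, via aryllithium 5 (not isolated), via aryne 6 (not isolated), via tris-silyl cycloadduct 7 (not isolated)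
Conditions: lithium 2,2,6,6-tetramethylpiperidide, THF, −78 to −20 °C; aq. NH4Cl; then HC(OMe)3, MeOH, CSA (cat.), rt
Reagents that add atoms: methanol, CO; trimethyl orthoformate, COC(OC)OC
Why: Aryne [2+2] cycloaddition with a ketene silyl acetal: the amide base removes the proton flanked by bromine and benzyloxy, LiBr is lost, and the silyloxy-bearing nucleophilic carbon of 4 adds to the aryne carbon remote from the benzyloxy group so that the ketal carbon ends next to it; acidic methanol with orthoformate then exchanges the labile bis(silyl) ketal for the dimethyl ketal and frees the alcohol, whose racemic centre is erased in step 4.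

Step 4
Reactants: 8 racemic 2,4-bis(benzyloxy)-8,8-dimethoxy-3-methylbicyclo[4.2.0]octa-1,3,5-trien-7-ol
Product: 9 2,4-bis(benzyloxy)-8,8-dimethoxy-3-methylbicyclo[4.2.0]octa-1,3,5-trien-7-one
Conditions: Dess–Martin periodinane, NaHCO3, CH2Cl2, 0 °C to rt
Reagents that add atoms: none
Why: Dess–Martin oxidation of a secondary benzylic alcohol under bicarbonate buffer should leave ketal and benzyl ethers untouched and give the monoketal of the benzocyclobutenedione.

Step 5
Reactants: 9 2,4-bis(benzyloxy)-8,8-dimethoxy-3-methylbicyclo[4.2.0]octa-1,3,5-trien-7-one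
Product: 10 (7S)-2,4-bis(benzyloxy)-8,8-dimethoxy-3-methylbicyclo[4.2.0]octa-1,3,5-trien-7-ol
Conditions: (R)-2-methyl-CBS-oxazaborolidine (20 mol %), BH3·SMe2, THF, −20 °C, slow addition of 9; MeOH
Reagents that add atoms: none
Why: Corey–Bakshi–Shibata reduction; with the quaternary dimethoxy carbon as the large group and the flat, tied-back arene as the small one, the (R)-catalyst should deliver hydride to the Re face of the ketone and set the (7S)-carbinol, which cannot epimerise later because its enol would be an antiaromatic benzocyclobutadiene.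

Step 6
Reactants: 10 (7S)-2,4-bis(benzyloxy)-8,8-dimethoxy-3-methylbicyclo[4.2.0]octa-1,3,5-trien-7-ol
Product: 11 (7S)-2,4-bis(benzyloxy)-7-(tert-butyldimethylsilyloxy)-8,8-dimethoxy-3-methylbicyclo[4.2.0]octa-1,3,5-triene
Conditions: TBSCl, imidazole, DMF, rt
Reagents that add atoms: tert-butyldimethylsilyl chloride, CC(C)(C)[Si](C)(C)Cl
Why: Standard silylation with the chloride and imidazole (a silyl triflate would activate the ketal); the ether blocks alkoxide formation and hence oxy-anion-accelerated opening of the four-membered ring in the basic steps ahead.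

Step 7
Reactants: 11 (7S)-2,4-bis(benzyloxy)-7-(tert-butyldimethylsilyloxy)-8,8-dimethoxy-3-methylbicyclo[4.2.0]octa-1,3,5-triene
Product: 12 (7S)-2,4-bis(benzyloxy)-5-bromo-7-(tert-butyldimethylsilyloxy)-8,8-dimethoxy-3-methylbicyclo[4.2.0]octa-1,3,5-triene
Conditions: NBS, MeCN, 0 °C, dark
Reagents that add atoms: N-bromosuccinimide, O=C1CCC(=O)N1Br
Why: Electrophilic aromatic bromination; the single free position of ring B is ortho and para to the two benzyloxy groups, and polar, dark conditions avoid benzylic radical bromination.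

Step 8
Reactants: 12 (7S)-2,4-bis(benzyloxy)-5-bromo-7-(tert-butyldimethylsilyloxy)-8,8-dimethoxy-3-methylbicyclo[4.2.0]octa-1,3,5-triene
Product: 15 (7S)-2,4-bis(benzyloxy)-7-(tert-butyldimethylsilyloxy)-8,8-dimethoxy-3-methylbicyclo[4.2.0]octa-1,3,5-trien-5-ol, via aryllithium 13 (not isolated), via lithium arylborate 14 (not isolated)
Conditions: B(OiPr)3, n-BuLi, THF, −78 °C (in situ trapping); then H2O2, NaOH aq., 0 °C
Reagents that add atoms: hydrogen peroxide, OO
Why: Bromine–lithium exchange with in situ borate trapping followed by oxidative ipso-hydroxylation of the arylboron species; at −78 °C the borate should capture the aryllithium faster than silyl migration or attack on the benzyl ethers can occur.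

Step 9
Reactants: 16 1-fluoro-3-methoxy-5-methylbenzene
Product: 18 2-fluoro-6-methoxy-4-methylbenzaldehyde, via aryllithium 17 (not isolated)
Conditions: n-BuLi, THF, −78 °C; DMF; aq. HCl
Reagents that add atoms: N,N-dimethylformamide, CN(C)C=O
Why: Directed ortho-metalation; the proton between fluorine and methoxy is the most acidic one, the ortho-fluoro aryllithium is stable at −78 °C, and DMF formylates it.

Step 10
Reactants: 18 2-fluoro-6-methoxy-4-methylbenzaldehyde
Product: 19 3-bromo-2-fluoro-6-methoxy-4-methylbenzaldehyde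
Conditions: NBS, DMF, rt
Reagents that add atoms: N-bromosuccinimide, O=C1CCC(=O)N1Br
Why: Electrophilic aromatic bromination para to the methoxy group and meta to the formyl group, at the less hindered of the two free positions.

Step 11
Reactants: 19 3-bromo-2-fluoro-6-methoxy-4-methylbenzaldehyde
Product: 20 benzyl 2-fluoro-3-formyl-4-methoxy-6-methylbenzoate
Conditions: Pd(OAc)2 (3 mol %), Xantphos, CO (1 atm), BnOH, Et3N, toluene, 80 °C
Reagents that add atoms: carbon monoxide, [C-]#[O+]; benzyl alcohol, OCc1ccccc1
Why: Palladium-catalysed alkoxycarbonylation of an aryl bromide: zerovalent palladium inserts into the C–Br bond, CO inserts, and benzyl alcohol cleaves the acyl complex, while triethylamine is too weak a base to trigger displacement of the fluoride.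

Step 12
Reactants: 15 (7S)-2,4-bis(benzyloxy)-7-(tert-butyldimethylsilyloxy)-8,8-dimethoxy-3-methylbicyclo[4.2.0]octa-1,3,5-trien-5-ol; 20 benzyl 2-fluoro-3-formyl-4-methoxy-6-methylbenzoate
Product: 21 benzyl 2-{[(7S)-2,4-bis(benzyloxy)-7-(tert-butyldimethylsilyloxy)-8,8-dimethoxy-3-methylbicyclo[4.2.0]octa-1,3,5-trien-5-yl]oxy}-3-formyl-4-methoxy-6-methylbenzoate
Conditions: Cs2CO3, DMF, 40 °C
Reagents that add atoms: none
Why: Nucleophilic aromatic substitution by addition–elimination; the fluoride is flanked by formyl and ester groups that stabilise the Meisenheimer adduct, so the hindered phenoxide of 15 should couple at 40 °C, below the temperature at which the oxygenated benzocyclobutene could open and lose its configuration.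

Step 13
Reactants: 21 benzyl 2-{[(7S)-2,4-bis(benzyloxy)-7-(tert-butyldimethylsilyloxy)-8,8-dimethoxy-3-methylbicyclo[4.2.0]octa-1,3,5-trien-5-yl]oxy}-3-formyl-4-methoxy-6-methylbenzoate
Product: 22 benzyl 2-{[(7S)-2,4-bis(benzyloxy)-7-(tert-butyldimethylsilyloxy)-8,8-dimethoxy-3-methylbicyclo[4.2.0]octa-1,3,5-trien-5-yl]oxy}-3-(hydroxymethyl)-4-methoxy-6-methylbenzoate
Conditions: NaBH4, THF/MeOH, 0 °C
Reagents that add atoms: none
Why: Chemoselective borohydride reduction of the aldehyde; the doubly ortho-substituted benzyl ester should not be touched at 0 °C.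

Step 14
Reactants: 22 benzyl 2-{[(7S)-2,4-bis(benzyloxy)-7-(tert-butyldimethylsilyloxy)-8,8-dimethoxy-3-methylbicyclo[4.2.0]octa-1,3,5-trien-5-yl]oxy}-3-(hydroxymethyl)-4-methoxy-6-methylbenzoate
Product: 23 benzyl 2-{[(7S)-2,4-bis(benzyloxy)-7-(tert-butyldimethylsilyloxy)-8,8-dimethoxy-3-methylbicyclo[4.2.0]octa-1,3,5-trien-5-yl]oxy}-3-[(tert-butyldimethylsilyloxy)methyl]-4-methoxy-6-methylbenzoate
Conditions: TBSCl, imidazole, DMF, rt
Reagents that add atoms: tert-butyldimethylsilyl chloride, CC(C)(C)[Si](C)(C)Cl
Why: Silylation of the primary benzylic alcohol, so that only a ring B phenol can meet the activated acid in step 16 and both silyl groups fall in one final operation.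

Step 15
Reactants: 23 benzyl 2-{[(7S)-2,4-bis(benzyloxy)-7-(tert-butyldimethylsilyloxy)-8,8-dimethoxy-3-methylbicyclo[4.2.0]octa-1,3,5-trien-5-yl]oxy}-3-[(tert-butyldimethylsilyloxy)methyl]-4-methoxy-6-methylbenzoate
Product: 24 2-{[(7S)-7-(tert-butyldimethylsilyloxy)-2,4-dihydroxy-8,8-dimethoxy-3-methylbicyclo[4.2.0]octa-1,3,5-trien-5-yl]oxy}-3-[(tert-butyldimethylsilyloxy)methyl]-4-methoxy-6-methylbenzoic acid
Conditions: H2 (1 atm), 10% Pd/C (palladium on carbon), EtOAc, rt
Reagents that add atoms: none
Why: Catalytic hydrogenolysis cleaves the benzyl ester and both benzyl ethers in one operation, while silyl ethers, ketal and diaryl ether should be inert in ethyl acetate at 1 atm.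

Step 16
Reactants: 24 2-{[(7S)-7-(tert-butyldimethylsilyloxy)-2,4-dihydroxy-8,8-dimethoxy-3-methylbicyclo[4.2.0]octa-1,3,5-trien-5-yl]oxy}-3-[(tert-butyldimethylsilyloxy)methyl]-4-methoxy-6-methylbenzoic acid
Product: 25 depsidone dimethyl ketal (ring C lactone between the ring A carboxyl and the 4-hydroxyl of the bicyclic unit; four-membered ring with C(OMe)2 and (S)-CH(OTBS) still fused to ring B)
Conditions: DCC, DMAP (cat.), CH2Cl2, high dilution, rt
Reagents that add atoms: none
Why: Carbodiimide (Steglich-type) lactonisation closes the seven-membered ring C; only the hydroxyl ortho to the ether oxygen can reach the activated carboxyl intramolecularly, and high dilution suppresses intermolecular acylation of the other phenol.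

Step 17
Reactants: 25 depsidone dimethyl ketal
Product: 26 depsidone-fused (S)-α-(tert-butyldimethylsilyloxy) benzocyclobutenone (ketone on the ring B carbon ortho to the free phenol; silyloxy carbon on the ring B carbon ortho to the ether oxygen)
Conditions: PPTS, acetone/H2O, 35 °C
Reagents that add atoms: water, O
Why: Mild acid-catalysed ketal hydrolysis; ionisation is assisted by the ortho phenol of ring B, while the hindered secondary and primary silyl ethers should survive pyridinium-level acidity.

Step 18
Reactants: 26 depsidone-fused (S)-α-(tert-butyldimethylsilyloxy) benzocyclobutenone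
Product: 28 bis(tert-butyldimethylsilyl) ether of the target with (S)-configured silyloxy phthalide carbon, via Criegee adduct 27 (not isolated)
Conditions: mCPBA, NaHCO3, CH2Cl2, 0 °C
Reagents that add atoms: 3-chloroperbenzoic acid, OOC(=O)c1cccc(Cl)c1
Why: The peracid adds to the strained, non-enolisable ketone to give Criegee adduct 27, and the bond from the carbonyl carbon to the silyloxy-bearing benzylic carbon then shifts to the proximal peroxide oxygen as 3-chlorobenzoate leaves. The closest known reaction type is the Baeyer–Villiger ring expansion of cyclobutanones and benzocyclobutenones, and of α-alkoxy ketones, in which the oxygenated carbon migrates. Ring D is closed by this 1,2-shift ring expansion of the four-membered ring (four to five atoms, both C–O bonds of the ring oxygen formed in one event, ring strain released), not by cyclisation of an open chain. No new stereocentre is formed: the centre set in step 5 migrates suprafacially with retention and becomes the lactol carbon without passing through an oxocarbenium ion. The selectivity needed is migration of the sp3 carbon rather than the ring B aryl carbon, which the oxygen lone pair and the benzylic character of that carbon secure; the bicarbonate buffer protects the new silyl acyl acetal, and at 0 °C the strained ketone should react far faster than the phenol ring or the aryl ester.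

Step 19
Reactants: 28 bis(tert-butyldimethylsilyl) ether of the target
Product: 29 CNP0367167.1 (target, (R)-configured lactol carbon)
Conditions: HF·pyridine, THF, 0 °C
Reagents that add atoms: none
Why: Fluoride cleavage of both Si–O bonds; no C–O bond at the lactol carbon is broken and the acidic, base-free medium disfavours ring opening to the formyl acid, so the configuration should be kept and the (R)-descriptor arises only from the change in substituent priority.

Compound list
1 | 5-bromo-1,3-dimethoxy-2-methylbenzene | COc1cc(Br)cc(OC)c1C | starting material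
2 | 5-bromo-2-methylbenzene-1,3-diol | Cc1c(O)cc(Br)cc1O | intermediate
3 | 1,3-bis(benzyloxy)-5-bromo-2-methylbenzene | Cc1c(OCc2ccccc2)cc(Br)cc1OCc1ccccc1 | intermediate
4 | tris(trimethylsilyloxy)ethene | C[Si](C)(C)OC=C(O[Si](C)(C)C)O[Si](C)(C)C | starting material
5 | 2,4-bis(benzyloxy)-6-bromo-3-methylphenyllithium (not isolated) | [Li]c1c(Br)cc(OCc2ccccc2)c(C)c1OCc1ccccc1 | intermediate
6 | 3,5-bis(benzyloxy)-4-methylbenzyne (not isolated) | CC1=C(OCc2ccccc2)C#CC=C1OCc1ccccc1 | intermediate
7 | racemic 2,4-bis(benzyloxy)-3-methyl-7,8,8-tris(trimethylsilyloxy)bicyclo[4.2.0]octa-1,3,5-triene (not isolated) | C[Si](C)(C)OC1c2cc(OCc3ccccc3)c(C)c(OCc3ccccc3)c2C1(O[Si](C)(C)C)O[Si](C)(C)C | intermediate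
8 | racemic 2,4-bis(benzyloxy)-8,8-dimethoxy-3-methylbicyclo[4.2.0]octa-1,3,5-trien-7-ol | OC1c2cc(OCc3ccccc3)c(C)c(OCc3ccccc3)c2C1(OC)OC | intermediate
9 | 2,4-bis(benzyloxy)-8,8-dimethoxy-3-methylbicyclo[4.2.0]octa-1,3,5-trien-7-one | O=C1c2cc(OCc3ccccc3)c(C)c(OCc3ccccc3)c2C1(OC)OC | intermediate
10 | (7S)-2,4-bis(benzyloxy)-8,8-dimethoxy-3-methylbicyclo[4.2.0]octa-1,3,5-trien-7-ol | O[C@H]1c2cc(OCc3ccccc3)c(C)c(OCc3ccccc3)c2C1(OC)OC | intermediate
11 | (7S)-2,4-bis(benzyloxy)-7-(tert-butyldimethylsilyloxy)-8,8-dimethoxy-3-methylbicyclo[4.2.0]octa-1,3,5-triene | CC(C)(C)[Si](C)(C)O[C@H]1c2cc(OCc3ccccc3)c(C)c(OCc3ccccc3)c2C1(OC)OC | intermediate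
12 | (7S)-2,4-bis(benzyloxy)-5-bromo-7-(tert-butyldimethylsilyloxy)-8,8-dimethoxy-3-methylbicyclo[4.2.0]octa-1,3,5-triene | CC(C)(C)[Si](C)(C)O[C@H]1c2c(Br)c(OCc3ccccc3)c(C)c(OCc3ccccc3)c2C1(OC)OC | intermediate
13 | 5-lithio derivative of 11 (not isolated) | CC(C)(C)[Si](C)(C)O[C@H]1c2c([Li])c(OCc3ccccc3)c(C)c(OCc3ccccc3)c2C1(OC)OC | intermediate
14 | lithium triisopropoxy(aryl)borate from 13 (not isolated) | [Li+].CC(C)O[B-](OC(C)C)(OC(C)C)c1c(OCc2ccccc2)c(C)c(OCc2ccccc2)c2c1[C@H](O[Si](C)(C)C(C)(C)C)C2(OC)OC | intermediate
15 | (7S)-2,4-bis(benzyloxy)-7-(tert-butyldimethylsilyloxy)-8,8-dimethoxy-3-methylbicyclo[4.2.0]octa-1,3,5-trien-5-ol | CC(C)(C)[Si](C)(C)O[C@H]1c2c(O)c(OCc3ccccc3)c(C)c(OCc3ccccc3)c2C1(OC)OC | intermediate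
16 | 1-fluoro-3-methoxy-5-methylbenzene | COc1cc(C)cc(F)c1 | starting material
17 | 2-fluoro-6-methoxy-4-methylphenyllithium (not isolated) | [Li]c1c(F)cc(C)cc1OC | intermediate
18 | 2-fluoro-6-methoxy-4-methylbenzaldehyde | COc1cc(C)cc(F)c1C=O | intermediate
19 | 3-bromo-2-fluoro-6-methoxy-4-methylbenzaldehyde | COc1cc(C)c(Br)c(F)c1C=O | intermediate
20 | benzyl 2-fluoro-3-formyl-4-methoxy-6-methylbenzoate | COc1cc(C)c(C(=O)OCc2ccccc2)c(F)c1C=O | intermediate
21 | diaryl ether aldehyde (benzyl ester, two benzyl ethers, ketal, (7S)-silyl ether) | COc1cc(C)c(C(=O)OCc2ccccc2)c(Oc2c(OCc3ccccc3)c(C)c(OCc3ccccc3)c3c2[C@H](O[Si](C)(C)C(C)(C)C)C3(OC)OC)c1C=O | intermediate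
22 | diaryl ether benzylic alcohol | COc1cc(C)c(C(=O)OCc2ccccc2)c(Oc2c(OCc3ccccc3)c(C)c(OCc3ccccc3)c3c2[C@H](O[Si](C)(C)C(C)(C)C)C3(OC)OC)c1CO | intermediate
23 | diaryl ether bis(silyl) ether | COc1cc(C)c(C(=O)OCc2ccccc2)c(Oc2c(OCc3ccccc3)c(C)c(OCc3ccccc3)c3c2[C@H](O[Si](C)(C)C(C)(C)C)C3(OC)OC)c1CO[Si](C)(C)C(C)(C)C | intermediate
24 | seco acid (free carboxyl, two free ring B phenols) | COc1cc(C)c(C(=O)O)c(Oc2c(O)c(C)c(O)c3c2[C@H](O[Si](C)(C)C(C)(C)C)C3(OC)OC)c1CO[Si](C)(C)C(C)(C)C | intermediate
25 | depsidone dimethyl ketal | COc1cc(C)c2c(c1CO[Si](C)(C)C(C)(C)C)Oc1c(c(C)c(O)c3c1[C@H](O[Si](C)(C)C(C)(C)C)C3(OC)OC)OC2=O | intermediate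
26 | depsidone-fused (S)-α-silyloxy benzocyclobutenone | COc1cc(C)c2c(c1CO[Si](C)(C)C(C)(C)C)Oc1c(c(C)c(O)c3c1[C@H](O[Si](C)(C)C(C)(C)C)C3=O)OC2=O | intermediate
27 | Criegee adduct of 26 with 3-chloroperbenzoic acid (not isolated) | COc1cc(C)c2c(c1CO[Si](C)(C)C(C)(C)C)Oc1c(c(C)c(O)c3c1[C@H](O[Si](C)(C)C(C)(C)C)C3(O)OOC(=O)c1cccc(Cl)c1)OC2=O | intermediate
28 | bis(tert-butyldimethylsilyl) ether of the target, (S) at the silyloxy phthalide carbon | COc1cc(C)c2c(c1CO[Si](C)(C)C(C)(C)C)Oc1c(c(C)c(O)c3c1[C@H](O[Si](C)(C)C(C)(C)C)OC3=O)OC2=O | intermediate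
29 | CNP0367167.1, (R) at the lactol carbon | COc1cc(C)c2c(c1CO)Oc1c(c(C)c(O)c3c1[C@H](O)OC3=O)OC2=O | target

Total step count: 19. Longest linear sequence: 16 steps (steps 1–8, then 12–19); ring A is made in the 3-step branch, steps 9–11.

Steps most likely to fail

Step 18. The risk is competing migration of the ring B aryl carbon, favoured by the free ortho hydroxyl in a Dakin-type pathway, or peracid oxidation of the electron-rich phenol ring. The fallback changes the substrate, not the oxidant. Setting out from 26, the phenol is silylated (TBSOTf, 2,6-lutidine, CH2Cl2, 0 °C) to the tris-silyl ketone F1, in which the arene is no longer an ortho-hydroxyaryl ketone and the carbonyl is no longer hydrogen-bonded. Buffered mCPBA should then give the tris-silyl lactone F2, and the HF·pyridine treatment of step 19 removes all three silyl groups, so the sequence comes back to the route at 29.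

Step 17. The risk is sluggish ionisation of the strained, inductively deactivated ketal, with loss of silyl ethers once the acid is strengthened. The fallback gives up the silyl groups on purpose. Setting out from 25, aqueous HCl in THF strips the ketal and both silyl ethers together and should give the (S)-hydroxy ketone triol F3. Buffered mCPBA then inserts oxygen next to the free carbinol carbon; the Baeyer–Villiger product of an α-hydroxy ketone is the lactol itself, so this comes back to the route at 29 without a fluoride step.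

Step 5. The risk is weak or reversed facial discrimination, because the two groups flanking the carbonyl are similar in size, together with uncatalysed reduction of the reactive strained ketone by borane. The fallback is a resolution through diastereomers. Setting out from racemic 8, esterification with (S)-O-methylmandelic acid (DCC, DMAP, CH2Cl2) gives the ester of the (7S)-alcohol F4 and the ester of the (7R)-alcohol F5. They are separated by chromatography or crystallisation and assigned by crystallography. DIBAL-H in CH2Cl2 at −78 °C then cleaves F4 reductively and comes back to the route at 10.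

Further compounds
F1 | step 18 | tris(tert-butyldimethylsilyl) ketone (26 with the ring B phenol silylated) | COc1cc(C)c2c(c1CO[Si](C)(C)C(C)(C)C)Oc1c(c(C)c(O[Si](C)(C)C(C)(C)C)c3c1[C@H](O[Si](C)(C)C(C)(C)C)C3=O)OC2=O
F2 | step 18 | tris(tert-butyldimethylsilyl) lactone (28 with the ring B phenol silylated) | COc1cc(C)c2c(c1CO[Si](C)(C)C(C)(C)C)Oc1c(c(C)c(O[Si](C)(C)C(C)(C)C)c3c1[C@H](O[Si](C)(C)C(C)(C)C)OC3=O)OC2=O
F3 | step 17 | depsidone-fused (S)-α-hydroxy benzocyclobutenone triol | COc1cc(C)c2c(c1CO)Oc1c(c(C)c(O)c3c1[C@H](O)C3=O)OC2=O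
F4 | step 5 | (7S)-2,4-bis(benzyloxy)-8,8-dimethoxy-3-methylbicyclo[4.2.0]octa-1,3,5-trien-7-yl (2S)-2-methoxy-2-phenylacetate | CO[C@H](C(=O)O[C@H]1c2cc(OCc3ccccc3)c(C)c(OCc3ccccc3)c2C1(OC)OC)c1ccccc1
F5 | step 5 | (7R)-2,4-bis(benzyloxy)-8,8-dimethoxy-3-methylbicyclo[4.2.0]octa-1,3,5-trien-7-yl (2S)-2-methoxy-2-phenylacetate | CO[C@H](C(=O)O[C@@H]1c2cc(OCc3ccccc3)c(C)c(OCc3ccccc3)c2C1(OC)OC)c1ccccc1
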